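The alpha run climbed to 17% by 8.00 min, then bent over and stood at 33% after 50.0 min. I assumed that the bend marks substrate being consumed by a side path, second order in [substrate], beside a catalysed path first order in [substrate] and proportional to the catalyst charge. The readings show no substrate, so this remains an assumption.

the same everywhere: substrate 0.033 M

| flask | partner | free catalyst | temperature | remark | time |
|---|---|---|---|---|---|
| alpha | 2 equiv | 0.14 mol% | 75 °C | run made earlier |  |
| Thursday's | 2.00 equiv | 0.29 mol% | 75 °C |  | 2.5 h |
| Wednesday's | 2.00 equiv | 0.29 mol% | 25 °C |  | 2.5 h |
| Saturday's | 2.00 equiv | 0.29 mol% | 50 °C |  | 2.5 h |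

alpha run (percent of the substrate charged)

| time / min | target / % |
|---|---|
| 3.00 | 5 |
| 8.00 | 17 |
| 15.0 | 18 |
| 25.0 | 25 |
| 30.0 | 29 |
| 50.0 | 33 |

(standard deviation of a reading: 2 percentage points)

1. the flask with the highest amount of target, in percent of the substrate charged ("all alike" if they lie within 1.5 percentage points) (Thursday's / Wednesday's / Saturday's / all alike)
2. final target, as a percentage of the substrate charged, in Thursday's
3. final target, as a percentage of the substrate charged, in Wednesday's
4. final target, as a percentage of the substrate charged, in Saturday's

- the earlier runs do not show what temperature does; that part of a forecast is a guess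
- a reading or a percentage of target counts all its forms, free or not
- no earlier run changes the charge of free catalyst; that part of a forecast is a guess

Dividing the rate of target by the rate of substrate loss removes time. What remains is ρ, the side rate over the catalysed rate at the charged [substrate], taken as an average over the run. With a the starting slope, the curve is target = ln(1 + ρ(1 − exp(−at)))/ρ, so its level is ln(1 + ρ)/ρ. Taking the alpha run's last reading as that level, with its scatter, I solved for ρ = 5.83, and this split ratio, a selectivity factor, is what I carried forward.

Thursday's has 2.07 times the catalyst, which I guessed would divide ρ by that factor, to 2.82. The alpha chord to 8.00 min, scaled the same way, gave Thursday's a starting slope of 0.0440 /min, as a share of the charge. Its level came to 47.6%, and the tangent meets that level at a knee near 10.8 min, so 2.5 h lies 13.9 knees out, on the flat.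

For temperature I guessed that both paths slow by a factor of 6.00 at each step, from 75 °C to 50 °C and from there to 25 °C, leaving ρ unchanged. Saturday's then reaches 37.6% and Wednesday's 13.7%, which puts Thursday's highest.

The forecast, higher than my level on Thursday's, named Thursday's with 63% (47% to 82%), Saturday's 42% (22% to 66%) and Wednesday's 14% (4% to 32%), and said of its two explanations that “the data fit both about equally”.

The flasks gave 47.4% in Thursday's, 43.3% in Saturday's and 12.0% in Wednesday's.

    substrate + free catalyst → catalyst intermediate A (k = 5400 /M/h, Ea = 52.0 kJ/mol)
    partner + catalyst intermediate A ⇌ catalyst intermediate B (K = 2.70 /M, k = 9670 /M/h, Ea = 45.0 kJ/mol, ΔH = −16.0 kJ/mol)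
    catalyst intermediate B → by-product + catalyst intermediate C (k = 142 /h, Ea = 85.0 kJ/mol)
    catalyst intermediate C → free catalyst + target (k = 20300 /h, Ea = 57.0 kJ/mol)
    substrate + target ⇌ idle adduct, settled at all times (K = 91.0 /M, ΔH = −57.0 kJ/mol)
    2 substrate → homo dimer (k = 8.19 /M/h, Ea = 53.0 kJ/mol)
    (constants at 25 °C)

Thursday's ended with substrate at 0%, homo dimer at 52.6% and free catalyst at 100%. Saturday's, left for 25.0 h, gave 44.2%, and taking that as its level gives ρ = 3.29. With x the share of substrate remaining, the time-free curve is target = ln((1 + ρ)/(1 + ρx))/ρ. The same flask read at 1.5 h had 5.28% of its substrate remaining, which puts its target at 39.4%, and that flask held 38.1%.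

The numbers in the tables stem from a simulated flask on assumed constants, noise included.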